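Product is what this flask makes, but the excess asked about is read from what stays behind, so the books are kept in fraction left.

| flask | left-handed substrate | right-handed substrate | partner | free catalyst | remark | time |
|---|---|---|---|---|---|---|
| grey | 0.10 M | 0.10 M | 0.30 M | 20 mM | the very flask that is asked about, followed so far |  |
| flask | 0.10 M | 0.10 M | 0.300 M | 20 mM |  | 2.0 h |
grey run (percent of the left-handed substrate and right-handed substrate together charged)

| time / min | right-handed substrate / % | left-handed substrate / % |
|---|---|---|
| 3.00 | 47.9 | 38.1 |
| 5.00 | 47.6 | 35.1 |
| 8.00 | 47.1 | 30.3 |
| 12.0 | 46.4 | 24.8 |
| 20.0 | 46.9 | 17.7 |
| 40.0 | 45.8 | 7.5 |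

(scatter of a reading: 0.3 percentage points)
- free catalyst is single-handed; left-handed substrate and right-handed substrate are mirror images of each other, charged as a racemate, each of them at the stated concentration
- reactions considered so far: free catalyst + left-handed substrate <-> catalyst intermediate A; free catalyst + right-handed substrate <-> catalyst intermediate B; partner + catalyst intermediate A -> free catalyst + left-handed product; partner + catalyst intermediate B -> free catalyst + right-handed product; left-handed product <-> right-handed product; partner -> decomposed reagent; partner -> decomposition product
1. whether the excess of right-handed substrate over left-handed substrate among what is left of the two reaches 80% by 2.0 h (yes / no)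
2. the highest excess of right-handed substrate over left-handed substrate among what is left of the two up to 2.0 h

The ledger follows the limiting reagent, the left-handed substrate, through the grey run at 40.0 min. Of the 50.0% charged, 7.5% stands and 42.5% has gone. The catalyst can hold at most 10.0%, so at least 32.5% has passed on to product. The right-handed substrate has lost 4.20% in the same time.

The entry that counts is the allowance, c(left-handed substrate)/c(right-handed substrate) at the wanted excess, 0.111. The grey run stands at 0.164, above it. With the right-handed substrate as read, the left-handed substrate must fall to 5.09%.

The last two readings give a pseudo-first-order constant of 0.0429 /min. My own reckoning, which holds that constant steady, closes the books at 0.818 h.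

The forecast says yes, with a top of 95%, and of the loss of partner it says “The decline isn't abrupt”.

The flask gives yes, with a top of 96.6%.

    free catalyst + left-handed substrate ⇌ catalyst intermediate A (K = 29.0 /M, k = 5.10 /M/s)
    free catalyst + right-handed substrate ⇌ catalyst intermediate B (K = 9.50 /M, k = 0.710 /M/s)
    partner + catalyst intermediate A → free catalyst + left-handed product (k = 0.0210 /M/s)
    partner + catalyst intermediate B → free catalyst + right-handed product (k = 4.40 × 10⁻⁴ /M/s)
    left-handed product ⇌ right-handed product (k = 0.00260 /s)
    partner → decomposed reagent (k = 1.30 × 10⁻⁴ /s)
    partner → decomposition product (k = 1.50 × 10⁻⁶ /s)

The flask passes 80% at 0.851 h, earlier than the 1.5 h half-life of partner by its step to decomposed reagent, and the allowance then puts the left-handed substrate at 5.02% beside 45.2% of right-handed substrate. At 2.00 h the flask holds 0.752% of left-handed substrate against 44.0% of right-handed substrate, a ratio of 0.0171, below the allowance.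

All runs come from a simulation from invented constants; the scatter is artificial.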